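**Retrosynthetic overview**
- Target ⇐ its 7-O-acetate by lipase-mediated neutral deacetylation (last step; spares C2 and the prenyl group).
- C8–prenyl bond ⇐ 5-O-prenyl ether by Eu(III)-catalysed Claisen–Cope rearrangement; the ether comes from (S)-isosakuranetin by 7-O-acetylation and 5-O-Mitsunobu prenylation.
- C2–aryl bond and the only stereocenter ⇐ Rh-catalysed asymmetric 1,4-addition of 4-methoxyphenylboronic acid to 5,7-bis(benzyloxy)chromone, then hydrogenolysis.
- Chromone ⇐ phloroacetophenone by bis-benzylation, enaminone formation and acid cyclisation.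
- Ring order: A ring purchased; pyranone (C) ring closed at the achiral stage; B ring added intact at C2; prenyl installed last.

Assumption: the target is (2S)-4′-O-methyl-8-prenylnaringenin (C2 = S from the SMILES). The (S)-ligand in step 4 is the antipode predicted by the Hayashi cyclic-enone model to give 2S; confirm by chiral HPLC/CD on the first run.

**Step 1**
Reactants: 1, 2′,4′,6′-trihydroxyacetophenone; 2, benzyl bromide
Product: 3, 1-[2,4-bis(benzyloxy)-6-hydroxyphenyl]ethanone
Conditions: BnBr (2.1 equiv), K2CO3, DMF, rt → 50 °C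
Reagents that add atoms: benzyl bromide, BrCc1ccccc1
Why: Williamson O-alkylation; the phenol hydrogen-bonded to the acetyl C=O is the least nucleophilic, so only the two non-chelated OH groups are benzylated.

**Step 2**
Reactants: 3; 4, N,N-dimethylformamide dimethyl acetal
Product: 5, (E)-1-[2,4-bis(benzyloxy)-6-hydroxyphenyl]-3-(dimethylamino)prop-2-en-1-one
Conditions: DMF-DMA (3 equiv), toluene, 95 °C
Reagents that add atoms: DMF-DMA, COC(OC)N(C)C (supplies the CH–NMe2 unit)
Why: Enaminone condensation of the acetyl CH3 with the amide acetal, the standard entry to 2,3-unsubstituted chromones; the chelated phenol stays free.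

**Step 3**
Reactants: 5
Product: 6, 5,7-bis(benzyloxy)-4H-chromen-4-one
Conditions: conc. HCl, CH2Cl2, rt → 40 °C
Reagents that add atoms: none
Why: Acid-promoted intramolecular oxa-Michael addition and loss of Me2NH closes the pyranone ring; benzyl aryl ethers are stable to these conditions.

**Step 4**
Reactants: 6; 7, 4-methoxyphenylboronic acid
Product: 8, (2S)-5,7-bis(benzyloxy)-2-(4-methoxyphenyl)chroman-4-one
Conditions: [RhCl(C2H4)2]2 (2.5 mol %), (S)-MeO-F12-BIPHEP (6 mol %), 7 (3 equiv), aq. K3PO4 (20 mol %), toluene/H2O, 25–35 °C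
Reagents that add atoms: 4-methoxyphenylboronic acid, COc1ccc(B(O)O)cc1 (aryl group; water supplies only H)
Why: Hayashi–Miyaura Rh-catalysed asymmetric 1,4-addition; the chiral bisphosphine–Rh–aryl species adds to one enantioface of the chromone C2=C3 bond, setting C2 as S, and the cod-free precatalyst (no racemic background) with near-neutral, low-temperature conditions avoids retro-oxa-Michael opening.

**Step 5**
Reactants: 8
Product: 9, (2S)-5,7-dihydroxy-2-(4-methoxyphenyl)chroman-4-one ((S)-isosakuranetin)
Conditions: H2 (1 atm), 10% Pd/C, EtOAc/MeOH, rt, stopped at full debenzylation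
Reagents that add atoms: none
Why: Neutral hydrogenolysis of both benzyl aryl ethers at 1 atm and rt leaves the flavanone C2–O bond and ketone intact, and no base or acid is present to epimerise C2; no alkene is yet in the molecule.

**Step 6**
Reactants: 9; 10, acetic anhydride
Product: 11, (2S)-5-hydroxy-2-(4-methoxyphenyl)-4-oxochroman-7-yl acetate
Conditions: Ac2O (1.05 equiv), pyridine, CH2Cl2, 0 °C
Reagents that add atoms: acetic anhydride, CC(=O)OC(C)=O
Why: Selective O-acylation; the 7-OH is the acidic, free phenol, whereas the 5-OH is locked in a hydrogen bond to C4=O and is not acetylated with one equivalent at 0 °C.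

**Step 7**
Reactants: 11; 12, 3-methylbut-2-en-1-ol (prenol)
Product: 13, (2S)-2-(4-methoxyphenyl)-5-[(3-methylbut-2-en-1-yl)oxy]-4-oxochroman-7-yl acetate
Conditions: PPh3, DIAD, THF, 0 °C → rt
Reagents that add atoms: prenol, CC(C)=CCO (prenyl group; its oxygen leaves as Ph3P=O)
Why: Mitsunobu etherification alkylates the chelated 5-OH under essentially neutral conditions, avoiding the basic alkylation that would open the flavanone and racemise C2; the acetate is untouched.

**Step 8**
Reactants: 13
Product: 14, (2S)-5-hydroxy-2-(4-methoxyphenyl)-8-(3-methylbut-2-en-1-yl)-4-oxochroman-7-yl acetate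
Conditions: Eu(fod)3 (10 mol %), acid-free CHCl3, 60 °C
Reagents that add atoms: none
Why: Lewis-acid-catalysed aromatic Claisen rearrangement to C6 followed by a Cope shift to C8 (para-Claisen–Cope) and rearomatisation delivers the linear prenyl group at C8; the 7-O-acyl group disfavours stopping at the crowded C6 reverse-prenyl stage, and C2 is remote and unaffected.

**Step 9**
Reactants: 14
Product: 15, (2S)-5,7-dihydroxy-2-(4-methoxyphenyl)-8-(3-methylbut-2-en-1-yl)chroman-4-one (target)
Conditions: immobilised Burkholderia cepacia lipase (Amano PS-IM), n-BuOH (10 equiv), THF, 40 °C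
Reagents that add atoms: none
Why: Lipase-catalysed transesterification (alcoholysis) of the aryl acetate in organic solvent at neutral pH frees the 7-OH without base, which would racemise the 5-hydroxyflavanone through its chalcone, and without acid, which would cyclise the prenyl group onto the 7-OH.

**Compound list**
1 | 2′,4′,6′-trihydroxyacetophenone | CC(=O)c1c(O)cc(O)cc1O | starting material
2 | benzyl bromide | BrCc1ccccc1 | starting material
3 | 1-[2,4-bis(benzyloxy)-6-hydroxyphenyl]ethanone | CC(=O)c1c(O)cc(OCc2ccccc2)cc1OCc1ccccc1 | intermediate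
4 | N,N-dimethylformamide dimethyl acetal | COC(OC)N(C)C | starting material
5 | (E)-1-[2,4-bis(benzyloxy)-6-hydroxyphenyl]-3-(dimethylamino)prop-2-en-1-one | CN(C)/C=C/C(=O)c1c(O)cc(OCc2ccccc2)cc1OCc1ccccc1 | intermediate
6 | 5,7-bis(benzyloxy)-4H-chromen-4-one | O=c1ccoc2cc(OCc3ccccc3)cc(OCc3ccccc3)c12 | intermediate
7 | 4-methoxyphenylboronic acid | COc1ccc(B(O)O)cc1 | starting material
8 | (2S)-5,7-bis(benzyloxy)-2-(4-methoxyphenyl)chroman-4-one | COc1ccc([C@@H]2CC(=O)c3c(OCc4ccccc4)cc(OCc4ccccc4)cc3O2)cc1 | intermediate
9 | (2S)-5,7-dihydroxy-2-(4-methoxyphenyl)chroman-4-one | COc1ccc([C@@H]2CC(=O)c3c(O)cc(O)cc3O2)cc1 | intermediate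
10 | acetic anhydride | CC(=O)OC(C)=O | starting material
11 | (2S)-5-hydroxy-2-(4-methoxyphenyl)-4-oxochroman-7-yl acetate | COc1ccc([C@@H]2CC(=O)c3c(O)cc(OC(C)=O)cc3O2)cc1 | intermediate
12 | 3-methylbut-2-en-1-ol | CC(C)=CCO | starting material
13 | (2S)-2-(4-methoxyphenyl)-5-[(3-methylbut-2-en-1-yl)oxy]-4-oxochroman-7-yl acetate | COc1ccc([C@@H]2CC(=O)c3c(OCC=C(C)C)cc(OC(C)=O)cc3O2)cc1 | intermediate
14 | (2S)-5-hydroxy-2-(4-methoxyphenyl)-8-(3-methylbut-2-en-1-yl)-4-oxochroman-7-yl acetate | COc1ccc([C@@H]2CC(=O)c3c(O)cc(OC(C)=O)c(CC=C(C)C)c3O2)cc1 | intermediate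
15 | (2S)-5,7-dihydroxy-2-(4-methoxyphenyl)-8-(3-methylbut-2-en-1-yl)chroman-4-one | COc1ccc([C@@H]2CC(=O)c3c(O)cc(O)c(CC=C(C)C)c3O2)cc1 | target

**Totals**
Total step count: 9. Longest linear sequence: 9 steps (1 → 15).

**Three steps most likely to fail**
1. Step 4 (asymmetric 1,4-addition): the 5,7-dialkoxychromone is a poor acceptor and the electron-rich boronic acid protodeboronates. Fallback: change the bond formed. Prepare 2′,4′,6′-trihydroxy-4-methoxychalcone (Claisen–Schmidt of the bis-MOM acetophenone with 4-methoxybenzaldehyde, then deprotection) and close the O1–C2 bond with a chalcone isomerase to give 9 directly.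
2. Step 8 (Claisen–Cope): 6-(1,1-dimethylallyl) isomer may form alongside the 8-prenyl product, and C2 could erode on prolonged Lewis-acid heating. Fallback: move the prenylation to the achiral stage. Run the 7-O-acetylation, 5-O-prenylation and rearrangement on 5,7-dihydroxychromone, separate regioisomers there, re-protect, then perform the asymmetric aryl addition on the 8-prenylchromone.
3. Step 9 (lipase deacetylation): the acetate flanked by the C8 prenyl group may be a slow lipase substrate. Fallback: from step 6 carry the 7-oxygen as a different acyl group. A butanoate is a much better lipase substrate; a chloroacetate can also be removed non-enzymatically with thiourea under neutral conditions.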